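The hydrindane is numbered C1 (ethylidene carbon), C2 (acetoxy carbon), C3, C3a, C4 (methylidene carbon), C5 (carbinol), C6 (angelate carbon), C7 (isopropyl carbon), C7a. The C5-hydroxy/C4-methylidene pair is treated as a transposed C4=C5 olefin, which makes the six-membered ring a Diels–Alder retron. One intramolecular [4+2] of an acyclic E,E,E-triene therefore makes C6–C7 and C3a–C7a, closes both rings and sets C6, C7, C7a and C3a. The precursor is a 2-deoxy-D-ribose chain: a 1-boryl-3-methyldiene (C6=C5–C4=C3a) joined through the acetonide-bearing C3–C2–C1 tether to an E-enone whose acetyl group on C7 later becomes isopropyl.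

Key step: step 6

Remark: α is the face of the C2 and C6 oxygens, β the opposite face; ylides 3 and 8, boronate 5 and acid 14 are taken as purchased.

Step 1
Reactants: 1 2-deoxy-D-ribose
Product: 2 3,4-O-isopropylidene-2-deoxy-D-ribopyranose
Conditions: 2-methoxypropene, PPTS (cat.), DMF, 0 °C
Reagents that add atoms: 2-methoxypropene, COC(C)=C
Why: Kinetic acetalisation of the cis-3,4-diol of the pyranose form with an enol ether leaves the anomeric hydroxyl free and touches no stereocentre.

Step 2
Reactants: 2 3,4-O-isopropylidene-2-deoxy-D-ribopyranose; 3 2-(triphenylphosphoranylidene)propanal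
Product: 4 (E)-hydroxy enal
Conditions: toluene, 90 °C
Reagents that add atoms: none
Why: Wittig olefination of the open-chain hydroxy-aldehyde tautomer with a stabilised ylide should give the (E)-2-methyl enal under neutral conditions that avoid oxa-Michael closure of the freed primary hydroxyl.

Step 3
Reactants: 4 (E)-hydroxy enal; 5 2-(dichloromethyl)-4,4,5,5-tetramethyl-1,3,2-dioxaborolane
Product: 6 (E,E)-dienylboronate alcohol
Conditions: CrCl2, LiI, THF, 25 °C
Reagents that add atoms: none
Why: Takai–Utimoto borylolefination (geminal dichromium reagent from 5) should convert the aldehyde into the (E)-alkenylboronate and tolerates the free alcohol and the acetal.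

Step 4
Reactants: 6 (E,E)-dienylboronate alcohol
Product: 7 dienylboronate aldehyde
Conditions: Dess–Martin periodinane, NaHCO3, CH2Cl2, 0 → 25 °C
Reagents that add atoms: none
Why: Dess–Martin oxidation under buffered conditions should give the α-alkoxy aldehyde without epimerisation and leave the dienylboronate intact.

Step 5
Reactants: 7 dienylboronate aldehyde; 8 1-(triphenylphosphoranylidene)propan-2-one
Product: 9 (E,E,E)-trienone
Conditions: CH2Cl2, 25 °C
Reagents that add atoms: none
Why: Wittig reaction with the stabilised acetonyl ylide should give the (E)-enone and thereby the complete E,E,E-triene.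

Step 6
Reactants: 9 (E,E,E)-trienone
Product: 10 trans-fused boryl ketone cycloadduct
Conditions: toluene (0.01 M), BHT (cat.), 120 °C, sealed tube
Reagents that add atoms: none
Why: Thermal type-1 intramolecular Diels–Alder reaction: the (1E,3E)-1-boryl-3-methyldiene (C6=C5–C4=C3a) adds suprafacially to the E-enone (C7=C7a) through a concerted, asynchronous transition state in which the C3a–C7a bond, β to the acetyl group, is the more advanced. The closest known reactions are the thermal cyclisations of terminally activated (E,E,E)-1,3,8-nonatrienes to trans-hydrindenes and the Diels–Alder reactions of 1-(pinacolboryl)dienes. The cyclohexene closes by the [4+2] itself and the cyclopentane closes in the fused mode through the internal C3a–C7a bond, the three-atom tether excluding the bridged regioisomer. Diene and dienophile geometry place the C6 boron cis to the C3a tether bond and the C7 acetyl trans to the C7a–C1 bond; endo placement of the s-cis acetyl group (secondary orbital overlap) gives the cis C6/C7 relation and the trans ring fusion; the cis-acetonide makes the diene add to the enone face anti to the C1–O bond, which fixes the absolute sense. The step needs endo and π-facial selectivity, which the terminal acyl group on C7 and the rigid dioxolane should secure, while the tether enforces the regiochemistry.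

Step 7
Reactants: 10 trans-fused boryl ketone cycloadduct
Product: 11 isopropenyl allylboronate
Conditions: Cp2TiMe2, toluene, 70 °C
Reagents that add atoms: dimethyltitanocene, [CH3-].[CH3-].[Ti+4].c1cc[cH-]c1.c1cc[cH-]c1
Why: Petasis methylenation is non-basic, so the acetyl group on the epimerisable C7 should become isopropenyl without loss of the C7 configuration set in step 6.

Step 8
Reactants: 11 isopropenyl allylboronate
Product: 12 isopropyl allylboronate
Conditions: H2 (1 atm), RhCl(PPh3)3 (cat.), toluene/EtOH, 25 °C
Reagents that add atoms: none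
Why: Homogeneous hydrogenation with Wilkinson's catalyst should saturate the 1,1-disubstituted olefin much faster than the trisubstituted ring olefin and creates no stereocentre.

Step 9
Reactants: 12 isopropyl allylboronate
Product: 13 C6 allylic alcohol
Conditions: H2O2 (30% aq), NaOH, THF, 0 °C
Reagents that add atoms: hydrogen peroxide, OO
Why: Alkaline peroxide oxidation of the secondary allylic boronate proceeds by 1,2-migration from boron to oxygen with retention at C6 and without allylic shift.

Step 10
Reactants: 13 C6 allylic alcohol; 14 angelic acid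
Product: 16 C6 angelate acetonide, via angelic 2,4,6-trichlorobenzoic anhydride 15 (not isolated)
Conditions: 14, 2,4,6-trichlorobenzoyl chloride, Et3N, toluene, 25 °C; then 13, 80 °C
Reagents that add atoms: 2,4,6-trichlorobenzoyl chloride, O=C(Cl)c1c(Cl)cc(Cl)cc1Cl (its atoms reach 15 only, not 16)
Why: Yamaguchi-type esterification through the mixed anhydride without DMAP should acylate the hindered secondary alcohol with angelic acid while keeping the Z geometry, and C6 is not touched.

Step 11
Reactants: 16 C6 angelate acetonide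
Product: 17 C1,C2-diol
Conditions: AcOH/H2O (4:1), 50 °C
Reagents that add atoms: none
Why: Acid hydrolysis of the isopropylidene acetal, which the secondary allylic ester and the trisubstituted olefin should survive.

Step 12
Reactants: 17 C1,C2-diol
Product: 18 C2 triethylsilyl ether
Conditions: Et3SiCl, imidazole, CH2Cl2, −40 °C
Reagents that add atoms: chlorotriethylsilane, CC[Si](Cl)(CC)CC
Why: Kinetic silylation should occur at the less hindered C2 hydroxyl because the C1 hydroxyl is flanked by the ring-fusion carbon C7a and the C7 isopropyl group.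

Step 13
Reactants: 18 C2 triethylsilyl ether
Product: 19 C1 ketone
Conditions: Dess–Martin periodinane, NaHCO3, CH2Cl2, 25 °C
Reagents that add atoms: none
Why: Dess–Martin oxidation of the remaining C1 alcohol under buffered, non-enolising conditions should keep C2 and C7a intact.

Step 14
Reactants: 19 C1 ketone
Product: 20 4β,5β-epoxy ketone
Conditions: mCPBA, NaHCO3, CH2Cl2, 0 °C
Reagents that add atoms: mCPBA, O=C(OO)c1cccc(Cl)c1
Why: Prilezhaev epoxidation should take the only electron-rich olefin (the angelate C=C is electron-poor) on the β face, anti to the pseudoaxial C6 ester, which places the C5 oxygen trans to the C6 oxygen.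

Step 15
Reactants: 20 4β,5β-epoxy ketone
Product: 21 (Z)-ethylidene epoxide
Conditions: EtPPh3Br, KHMDS, THF, −78 → 25 °C
Reagents that add atoms: ethyltriphenylphosphonium bromide, CC[P+](c1ccccc1)(c1ccccc1)c1ccccc1.[Br-]
Why: Wittig reaction of the non-stabilised ylide with the α-silyloxy ketone should place the methyl group cis to the oxygen-bearing C2 (the known Z-directing effect of an α-oxygen substituent, helped by steric shielding on the C7a side), giving the Z-ethylidene.

Step 16
Reactants: 21 (Z)-ethylidene epoxide
Product: 23 C2 acetate epoxide, via C2 alcohol 22 (not isolated)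
Conditions: TBAF, AcOH, THF, 0 °C; then Ac2O, pyridine, 25 °C
Reagents that add atoms: acetic anhydride, CC(=O)OC(C)=O
Why: Buffered fluoride should cleave the triethylsilyl ether and the liberated C2 alcohol is acetylated in the same flask, epoxide, angelate and ethylidene being inert to both reagents.

Step 17
Reactants: 23 C2 acetate epoxide
Product: 24 target CNP0113604.1
Conditions: Cp2TiCl2, Mn, THF, 25 °C; then 1 M HCl
Reagents that add atoms: none
Why: Titanocene(III)-mediated epoxide isomerisation: homolysis of the tertiary C4–O bond and hydrogen abstraction from the adjacent methyl group by a second titanium(III) should give the exocyclic olefin and the C5 alcohol with the configuration set in step 14.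

Compound list
1 | 2-deoxy-D-ribose (drawn as the open-chain aldehyde) | O=CC[C@H](O)[C@H](O)CO | starting material
2 | 3,4-O-isopropylidene-2-deoxy-D-ribopyranose (lactol, both anomers) | OC1C[C@H](O3)[C@H](OC3(C)C)CO1 | intermediate
3 | 2-(triphenylphosphoranylidene)propanal | CC(C=O)=P(c1ccccc1)(c1ccccc1)c1ccccc1 | starting material
4 | (E)-hydroxy enal: (2E)-4-[(4S,5R)-5-(hydroxymethyl)-2,2-dimethyl-1,3-dioxolan-4-yl]-2-methylbut-2-enal | O=C/C(C)=C/C[C@H](O3)[C@H](OC3(C)C)CO | intermediate
5 | 2-(dichloromethyl)-4,4,5,5-tetramethyl-1,3,2-dioxaborolane | ClC(Cl)B1OC(C)(C)C(C)(C)O1 | starting material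
6 | (E,E)-dienylboronate alcohol: [(4R,5S)-2,2-dimethyl-5-[(2E,4E)-3-methyl-5-(pinacolboryl)penta-2,4-dien-1-yl]-1,3-dioxolan-4-yl]methanol | CC1(C)OB(OC1(C)C)/C=C/C(C)=C/C[C@H](O3)[C@H](OC3(C)C)CO | intermediate
7 | dienylboronate aldehyde: the dioxolane-4-carbaldehyde from 6, cis-acetonide retained | CC1(C)OB(OC1(C)C)/C=C/C(C)=C/C[C@H](O3)[C@H](OC3(C)C)C=O | intermediate
8 | 1-(triphenylphosphoranylidene)propan-2-one | CC(=O)C=P(c1ccccc1)(c1ccccc1)c1ccccc1 | starting material
9 | (E,E,E)-trienone: (3E)-4-[(4R,5S)-2,2-dimethyl-5-[(2E,4E)-3-methyl-5-(pinacolboryl)penta-2,4-dien-1-yl]-1,3-dioxolan-4-yl]but-3-en-2-one | CC1(C)OB(OC1(C)C)/C=C/C(C)=C/C[C@H](O3)[C@H](OC3(C)C)/C=C/C(C)=O | intermediate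
10 | trans-fused boryl ketone cycloadduct: 4-methyl-hexahydroindene with C4=C5 olefin, 6α-Bpin, 7α-acetyl, 1α,2α-acetonide, 3a-H β, 7a-H α | CC1=C[C@@H](B4OC(C)(C)C(C)(C)O4)[C@@H](C(C)=O)[C@@H]2[C@@H](O3)[C@@H](OC3(C)C)C[C@@H]12 | intermediate
11 | isopropenyl allylboronate (7α-prop-1-en-2-yl analogue of 10) | CC1=C[C@@H](B4OC(C)(C)C(C)(C)O4)[C@@H](C(C)=C)[C@@H]2[C@@H](O3)[C@@H](OC3(C)C)C[C@@H]12 | intermediate
12 | isopropyl allylboronate (7α-isopropyl) | CC1=C[C@@H](B4OC(C)(C)C(C)(C)O4)[C@@H](C(C)C)[C@@H]2[C@@H](O3)[C@@H](OC3(C)C)C[C@@H]12 | intermediate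
13 | C6 allylic alcohol (6α-OH, 7α-isopropyl, 1α,2α-acetonide) | CC1=C[C@@H](O)[C@@H](C(C)C)[C@@H]2[C@@H](O3)[C@@H](OC3(C)C)C[C@@H]12 | intermediate
14 | angelic acid, (Z)-2-methylbut-2-enoic acid | C/C=C(/C)C(=O)O | starting material
15 | angelic 2,4,6-trichlorobenzoic anhydride (not isolated) | C/C=C(/C)C(=O)OC(=O)c1c(Cl)cc(Cl)cc1Cl | intermediate
16 | C6 angelate acetonide | CC1=C[C@@H](OC(=O)/C(C)=C\C)[C@@H](C(C)C)[C@@H]2[C@@H](O3)[C@@H](OC3(C)C)C[C@@H]12 | intermediate
17 | C1,C2-diol (1α,2α-diol, 6α-angelate) | CC1=C[C@@H](OC(=O)/C(C)=C\C)[C@@H](C(C)C)[C@@H]2[C@@H](O)[C@@H](O)C[C@@H]12 | intermediate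
18 | C2 triethylsilyl ether with free 1α-OH | CC1=C[C@@H](OC(=O)/C(C)=C\C)[C@@H](C(C)C)[C@@H]2[C@@H](O)[C@@H](O[Si](CC)(CC)CC)C[C@@H]12 | intermediate
19 | C1 ketone (trans-fused hydrindenone, 2α-OTES, 6α-angelate) | CC1=C[C@@H](OC(=O)/C(C)=C\C)[C@@H](C(C)C)[C@@H]2C(=O)[C@@H](O[Si](CC)(CC)CC)C[C@@H]12 | intermediate
20 | 4β,5β-epoxy ketone (4α-methyl) | C[C@@]12O[C@@H]1[C@@H](OC(=O)/C(C)=C\C)[C@@H](C(C)C)[C@@H]3C(=O)[C@@H](O[Si](CC)(CC)CC)C[C@@H]23 | intermediate
21 | (Z)-ethylidene epoxide (ethylidene methyl cis to C2, 2α-OTES) | C[C@@]12O[C@@H]1[C@@H](OC(=O)/C(C)=C\C)[C@@H](C(C)C)[C@@H]3/C(=C/C)[C@@H](O[Si](CC)(CC)CC)C[C@@H]23 | intermediate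
22 | C2 alcohol (2α-OH epoxide, not isolated) | C[C@@]12O[C@@H]1[C@@H](OC(=O)/C(C)=C\C)[C@@H](C(C)C)[C@@H]3/C(=C/C)[C@@H](O)C[C@@H]23 | intermediate
23 | C2 acetate epoxide (2α-OAc, 6α-angelate, 4β,5β-epoxide) | C[C@@]12O[C@@H]1[C@@H](OC(=O)/C(C)=C\C)[C@@H](C(C)C)[C@@H]3/C(=C/C)[C@@H](OC(C)=O)C[C@@H]23 | intermediate
24 | CNP0113604.1: 2α-acetoxy-6α-angeloyloxy-(1Z)-ethylidene-5β-hydroxy-7α-isopropyl-4-methylidene-trans-hydrindane | C=C1[C@H](O)[C@@H](OC(=O)/C(C)=C\C)[C@@H](C(C)C)[C@@H]2/C(=C/C)[C@@H](OC(C)=O)C[C@@H]12 | target

Total step count: 17. Longest linear sequence: 17 steps (1 → 24); all other partners are purchased.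

Steps most likely to fail

Step 6. The thermal cycloaddition may proceed with poor endo/exo or facial control, so that cis-fused or C7-epimeric adducts form alongside 10. The fallback sets out from aldehyde 7 and changes the dienophile to an enal that is activated as an iminium ion. Wittig reaction of 7 with (triphenylphosphoranylidene)acetaldehyde should give the (E,E,E)-trienal F1. Its intramolecular Diels–Alder reaction, catalysed by 5-benzyl-2-tert-butyl-3-methylimidazolidin-4-one trifluoroacetate (the enantiomer matched to the acetonide), should give the endo, trans-fused aldehyde cycloadduct F2. Methyl addition with MeTi(OiPr)3 should give the secondary carbinol F3, and Dess–Martin oxidation comes back to the route at ketone 10.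

Step 15. Addition of the ylide to the hindered ketone may be slow, so that enolisation competes, or the olefin geometry may come out as a mixture. The fallback sets out from epoxy ketone 20. Horner–Wittig addition of lithiated ethyldiphenylphosphine oxide at −78 °C should give the β-hydroxy phosphine oxide F4 as separable diastereomers. The adduct that leads to the Z-olefin is purified and eliminated stereospecifically (syn) with NaH in DMF, which comes back to the route at 21.

Step 17. The titanium(III) opening may end in deoxygenation to the olefin, or hydrogen may be abstracted from C3a instead of the methyl group. The fallback sets out from epoxide 23 and uses an ionic opening: TMSOTf and 2,6-lutidine, then DBU, should open the epoxide at the tertiary carbon and remove a methyl proton to give the allylic trimethylsilyl ether F5. Dilute aqueous acid then removes the silyl group and comes back to the route at target 24.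

Further compounds
F1 | step 6 | (E,E,E)-trienal | CC1(C)OB(OC1(C)C)/C=C/C(C)=C/C[C@H](O3)[C@H](OC3(C)C)/C=C/C=O
F2 | step 6 | trans-fused aldehyde cycloadduct (7α-formyl analogue of 10) | CC1=C[C@@H](B4OC(C)(C)C(C)(C)O4)[C@@H](C=O)[C@@H]2[C@@H](O3)[C@@H](OC3(C)C)C[C@@H]12
F3 | step 6 | secondary carbinol (7α-(1-hydroxyethyl), carbinol centre as formed) | CC1=C[C@@H](B4OC(C)(C)C(C)(C)O4)[C@@H](C(C)O)[C@@H]2[C@@H](O3)[C@@H](OC3(C)C)C[C@@H]12
F4 | step 15 | β-hydroxy phosphine oxide (C1 carbinol with 1-(diphenylphosphoryl)ethyl group, single separated diastereomer) | C[C@@]12O[C@@H]1[C@@H](OC(=O)/C(C)=C\C)[C@@H](C(C)C)[C@@H]3C(O)(C(C)P(=O)(c4ccccc4)c4ccccc4)[C@@H](O[Si](CC)(CC)CC)C[C@@H]23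
F5 | step 17 | allylic trimethylsilyl ether of 24 (5β-OTMS) | C=C1[C@H](O[Si](C)(C)C)[C@@H](OC(=O)/C(C)=C\C)[C@@H](C(C)C)[C@@H]2/C(=C/C)[C@@H](OC(C)=O)C[C@@H]12
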